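**Remark on the chemistry.** Germacrane numbering is used for every compound (C1–C10 ring, C11–C13 acrylate unit, C14 = methyl on C10, C15 = carbon on C4); α/β refer to the usual drawing with H-7 α. In the bicyclic precursors ring A is C1–C5/C10 and ring B is C5–C10. The target is read as (1R,6R,7R,8R,10R): 1β,10α-epoxide, 6α,12-olide, 8β-ester, C2=C3 Z, C4=C5 with C3 and C6 cis (E by CIP).

## Structural features

The target is a germacranolide: a ten-membered carbocycle (C1–C10) carrying a trans-fused α-methylene-γ-butyrolactone across C6–C7 (O on C6, C11=C13, C12=O). The ring holds three contiguous sp3 stereocenters, C6, C7 and C8 (8β-acyloxy), and, across the ring, the epoxide pair C1/C10 with a quaternary C10. Between them lies a diene, C2=C3–C4=C5, in which both double bonds are cis with respect to the ring, while the C1–C10 epoxide is trans. Fragile groups are the dienyl epoxide (acid, SN2′), the methylene lactone (Michael acceptor), the Z-enoate with its allylic acetate (isomerization, acyl transfer) and the primary allylic alcohol C15. The real difficulty is the strained ten-membered ring with two ring-cis alkenes and one trans unit, and the relation of C1/C10 to the remote triad C6–C8. The key step exploits the fact that C10(O)–C1(O)–C2=C3–C4=C5 is a cyclodeca-1(10),2,4-triene in disguise. C5 and C10 are the termini of a hexatriene, so the ten-membered ring is the electrocyclic ring-opened form of a cyclohexa-1,3-diene (ring A) fused to a cyclohexane (ring B) at C5–C10. C2=C3 is then cis by necessity, and the other two geometries follow from the configuration at C5 and C10.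

## Logic of the disconnections

29 ⇒ 28. Only the O–Si bond at C15 is cut. A free allylic alcohol would compete in the oxidation that makes the epoxide; the forward step must avoid acid (dienyl epoxide) and free alkoxide (acetate, methylene lactone).

28 ⇒ 27. The C1–O and C10–O bonds are cut. The epoxide is a masked E-alkene, and its removal exposes the 1(10),2,4-triene. The forward step must pick C1=C10 among five alkenes and the right face, at low temperature.

27 ⇒ 26. In the retro direction the C5–C10 bond is formed: the ten-membered ring and its three alkene geometries collapse to a cis-fused hexalin with two sp3 centers. The forward photochemical opening must turn C9 outward (C1=C10 E) and C6 inward (C4=C5 ring-cis). This requires the 5α-H/10α-CH3 cis fusion in 26, held by the trans-lactone.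

26 ⇒ 20 + 25. The C8–O ester bond is cut, with inversion at C8. The sensitive Z-acyl group comes last before the key step, and C8 may be α (equatorial) in all earlier compounds, which the ring B closure needs. The forward step is an SN2 reaction at a hindered secondary carbon.

20 ⇒ 19 ⇒ 16. The C11=C13 bond is cut (one carbon from an iminium salt). The Michael acceptor is thereby absent during all enolate chemistry on ring A.

16 ⇒ 15 ⇒ 14 ⇒ 13. The C4–C15 bond is cut and the C3 oxygen restored. The ring A diene reduces to an enone whose only enolizable position is C4. The forward steps need ketone-over-lactone selectivity.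

13 ⇒ 12 ⇒ 11. The C5–C6 bond (ring B) and the O6–C12 bond (lactone) are cut. The bicycle with five stereocenters becomes an achiral cyclohexadienone carrying a chain with two stereocenters. The forward step must distinguish the two enone arms; an all-equatorial chair does this only if C7/C8 are syn (8α-O).

11 ⇒ 10 ⇒ 9 ⇒ 8 ⇒ 7 + 4. The C7–C8 bond is cut (aldol); the rest is oxidation-state and protecting-group change. Both chain stereocenters come from one auxiliary-controlled step, which must be syn-selective and tolerate the dienone.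

4 ⇒ 3 ⇒ 1 + 2. The C9–C10 bond is cut, then one carbon of the allyl group. Ring A with its quaternary C10 comes from a cresol by dearomatization. The forward step must attack the para carbon.

7 ⇒ 5 + 6 and 25 ⇒ 24 ⇒ 23 ⇒ 21. An N–C(acyl) bond is cut in the first; the acid is traced to a butenolide whose ring fixes the Z geometry. The forward sequence must keep the hydroxy acid from relactonizing.

## Other disconnections considered

Alternative 1: (the first that comes to mind) Cut C6–C7 and the lactone C–O bond. Forward: intramolecular allylation of the (2Z,4E)-dienal A1 by its 2-(bromomethyl)acrylate terminus (CrCl2 with catalytic NiCl2), giving macrocycle A2. Grounds against: the Z,E-dienal can isomerize or close to a 2H-pyran (oxa-6π). The closure must pay for ring strain with both cis alkenes and the trans epoxide already in place. The cyclic transition state relates C6/C7 to C8 but not reliably to C1/C10. The chosen plan makes the medium ring by cutting a bond, not by closing one, and derives all three geometries from two sp3 centers.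

Alternative 2: Cut C6–C7 by [2,3]-Wittig ring contraction of the 13-membered bis-allylic ether A3 (anion at C6, bond to C7, C11=C13 formed) to alcohol A4. Grounds against: a 13-membered ring must be closed first. The C6 anion is a pentadienyl anion whose C2 terminus is β to the epoxide oxygen, so epoxide opening competes. C6/C7 configuration relative to C8 and C1/C10 depends on an unpredictable macrocyclic transition state, and C12 still has to be oxidized. The step count is not lower.

Alternative 3: Cut C2=C3 by diene–ene ring-closing metathesis of A5 (second-generation Grubbs catalyst), which would give A2. Grounds against: Z-selectivity in a ten-membered conjugated diene is not assured. The ruthenium carbene can enter at C4=C5 (ring-contracted product) or at the methylene lactone, and a vinyl epoxide next to the carbene is labile. The three geometries are not linked to any stereocenter as they are in the chosen plan.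

Key step: step 19

## Steps

Step 1
Reactants: 1 4-methylphenol; 2 allyltrimethylsilane
Product: 3 4-methyl-4-(prop-2-en-1-yl)cyclohexa-2,5-dien-1-one
Conditions: PhI(OAc)2, (CF3)2CHOH/CH2Cl2, −20 → 0 °C
Reagents that add atoms: none
Why: Oxidative dearomatization: the phenoxenium-type intermediate from 1 is captured at the para carbon by the allylsilane (Hosomi–Sakurai-type attack) and the para methyl blocks rearomatization, so quaternary C10 and ring A arise in one operation; 3 is achiral.

Step 2
Reactants: 3
Product: 4 2-(1-methyl-4-oxocyclohexa-2,5-dien-1-yl)acetaldehyde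
Conditions: O3, CH2Cl2/MeOH, −78 °C; Me2S
Reagents that add atoms: ozone, [O-][O+]=O
Why: Ozonolysis with reductive work-up; the monosubstituted alkene is the only electron-rich C=C, the two enone double bonds are deactivated toward ozone.

Step 3
Reactants: 5 4-tert-butoxy-4-oxobutanoic acid; 6 (4R)-4-benzyl-1,3-oxazolidin-2-one
Product: 7 tert-butyl 4-[(4R)-4-benzyl-2-oxo-1,3-oxazolidin-3-yl]-4-oxobutanoate
Conditions: t-BuCOCl, Et3N, THF, −20 °C; then 6, LiCl, 23 °C
Reagents that add atoms: none
Why: N-Acylation through the mixed pivalic anhydride; the hindered pivaloyl carbonyl is not attacked.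

Step 4
Reactants: 7; 4
Product: 8 tert-butyl (3R,4S)-3-{[(4R)-4-benzyl-2-oxo-1,3-oxazolidin-3-yl]carbonyl}-4-hydroxy-5-(1-methyl-4-oxocyclohexa-2,5-dien-1-yl)pentanoate
Conditions: n-Bu2BOTf, i-Pr2NEt, CH2Cl2, −78 → 0 °C; 4, −78 °C; pH 7 buffer/MeOH work-up
Reagents that add atoms: none
Why: Evans syn-aldol: the Z-boron enolate reacts through a closed Zimmerman–Traxler chair on the face left open by the benzyl group, setting C7 (R) and C8 (S) syn; the dienone is inert to the boron enolate at −78 °C.

Step 5
Reactants: 8
Product: 9 4-O-triethylsilyl ether of 8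
Conditions: Et3SiCl, imidazole, DMF, 0 °C
Reagents that add atoms: chlorotriethylsilane, CC[Si](Cl)(CC)CC
Why: Silylation under non-Lewis-acidic conditions blocks retro-aldol and lactonization of O8 onto the tert-butyl ester.

Step 6
Reactants: 9
Product: 10 tert-butyl (3S,4S)-3-(hydroxymethyl)-5-(4-hydroxy-1-methylcyclohexa-2,5-dien-1-yl)-4-(triethylsilyloxy)pentanoate (both ring carbinol epimers)
Conditions: LiBH4, MeOH (3 equiv), THF, 0 °C
Reagents that add atoms: none
Why: Hydride cleavage of the imide to the primary alcohol with release of the auxiliary; the dienone is reduced 1,2 at the same time (epimers erased in step 7) and the tert-butyl ester is untouched.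

Step 7
Reactants: 10
Product: 11 tert-butyl (3R,4S)-3-formyl-5-(1-methyl-4-oxocyclohexa-2,5-dien-1-yl)-4-(triethylsilyloxy)pentanoate
Conditions: DMP (1,1,1-triacetoxy-1,2-benziodoxol-3-one, 3 equiv), NaHCO3, CH2Cl2, 0 → 23 °C
Reagents that add atoms: none
Why: Dess–Martin oxidation returns the dienone from the bis-allylic alcohol and takes the primary alcohol to the C6 aldehyde under buffered conditions that should not epimerize C7.

Step 8
Reactants: 11
Product: 13 10α-methyl-3-oxo-8α-(triethylsilyloxy)-5αH,7αH-13,15-dinoreudesm-1-en-12,6α-olide (cis-fused rings A/B, trans lactone), via hydroxy tert-butyl ester 12 (not isolated)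
Conditions: SmI2 (2.2 equiv), t-BuOH (2 equiv), THF, −78 °C; then 23 °C, 2 h
Reagents that add atoms: none
Why: Reductive aldehyde–enone (ketyl–olefin) cyclization, 6-exo-trig: the C6 ketyl adds perpendicular to one enone arm through a chair in which the samarium alkoxide, C11 and OSiEt3 are all equatorial, which selects the arm and sets C5 (α-H), C6 (α-O) and C10 (α-CH3, C1 axial) from C7/C8. The alternative arm would force C11 and O8 axial. The trivalent samarium alkoxide then closes the trans γ-lactone on the tert-butyl ester.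

Step 9
Reactants: 13
Product: 14 4-[(triisopropylsilyloxy)methyl] derivative of 13 (C4 epimers)
Conditions: LiN(i-Pr)2 (1.0 equiv), THF, −78 °C; (i-Pr)3SiOCH2Cl, −78 → −30 °C
Reagents that add atoms: (triisopropylsilyloxy)methyl chloride, ClCO[Si](C(C)C)(C(C)C)C(C)C
Why: The α′-enolate of the enone (more acidic than the lactone α-CH2, and C10 is quaternary) is C-alkylated by the alkoxymethyl chloride, which brings in C15 already protected; the C4 center later becomes sp2.

Step 10
Reactants: 14
Product: 15 3-(trifluoromethylsulfonyloxy)-15-(triisopropylsilyloxy)-8α-(triethylsilyloxy)-10α-methyl-5αH,7αH-13-noreudesma-1,3-dien-12,6α-olide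
Conditions: Tf2O, 2,6-di-tert-butyl-4-methylpyridine, CH2Cl2, 0 °C
Reagents that add atoms: triflic anhydride, O=S(=O)(OS(=O)(=O)C(F)(F)F)C(F)(F)F
Why: Enol triflate formation under non-basic conditions engages only the ketone and can only run toward C4, giving the 1,3-dien-3-yl triflate.

Step 11
Reactants: 15
Product: 16 15-(triisopropylsilyloxy)-8α-(triethylsilyloxy)-10α-methyl-5αH,7αH-13-noreudesma-1,3-dien-12,6α-olide
Conditions: Pd(OAc)2 (5 mol %), PPh3, n-Bu3N, HCO2H, DMF, 60 °C
Reagents that add atoms: none
Why: Palladium-catalysed formate reduction of the vinyl triflate (oxidative addition to zerovalent palladium, formate exchange, loss of CO2, reductive elimination) gives the homoannular diene; 60 °C is below the range of [1,5]-hydrogen shifts.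

Step 12
Reactants: 16
Product: 17 11-[(dimethylamino)methyl] derivative of 16 (C11 epimers)
Conditions: LiN(i-Pr)2 (1.2 equiv), THF, −78 °C; CH2=NMe2+ I−, −78 → 0 °C
Reagents that add atoms: dimethyl(methylidene)ammonium iodide, C=[N+](C)C.[I-]
Why: Mannich reaction of the lactone enolate, now the only acidic site; the C11 configuration is irrelevant.

Step 13
Reactants: 17
Product: 19 15-(triisopropylsilyloxy)-8α-(triethylsilyloxy)-10α-methyl-5αH,7αH-eudesma-1,3,11(13)-trien-12,6α-olide, via ammonium iodide 18 (not isolated)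
Conditions: MeI, MeOH, 23 °C; then NaHCO3 (aq.), EtOAc, 23 °C
Reagents that add atoms: none
Why: Exhaustive N-methylation and E1cB loss of trimethylamine give the exocyclic methylene with no base stronger than bicarbonate.

Step 14
Reactants: 19
Product: 20 8α-hydroxy-15-(triisopropylsilyloxy)-10α-methyl-5αH,7αH-eudesma-1,3,11(13)-trien-12,6α-olide
Conditions: PPTS (cat.), MeOH/CH2Cl2, 0 °C
Reagents that add atoms: none
Why: Acid-catalysed methanolysis removes the secondary triethylsilyl ether while the primary triisopropylsilyl ether should survive.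

Step 15
Reactants: 21 3-methylfuran-2(5H)-one
Product: 23 4-methoxybenzyl (2Z)-4-hydroxy-2-methylbut-2-enoate, via sodium carboxylate 22 (not isolated)
Conditions: NaOH (1.0 equiv), H2O/MeOH, 23 °C; evaporate; 4-MeOC6H4CH2Cl, n-Bu4NI (cat.), DMF, 0 → 23 °C
Reagents that add atoms: sodium hydroxide, [Na+].[OH-]; 4-methoxybenzyl chloride, COc1ccc(CCl)cc1
Why: Saponification opens the butenolide with the Z geometry fixed by the ring; O-alkylation of the carboxylate traps the hydroxy acid before it can relactonize.

Step 16
Reactants: 23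
Product: 24 4-methoxybenzyl (2Z)-4-acetoxy-2-methylbut-2-enoate
Conditions: Ac2O, pyridine, DMAP (cat.), CH2Cl2, 0 °C
Reagents that add atoms: acetic anhydride, CC(=O)OC(C)=O
Why: Acetylation of the primary allylic alcohol removes the nucleophile that would relactonize.

Step 17
Reactants: 24
Product: 25 (2Z)-4-acetoxy-2-methylbut-2-enoic acid
Conditions: CF3CO2H, anisole, CH2Cl2, 0 °C
Reagents that add atoms: none
Why: Acidolysis of the 4-methoxybenzyl ester with a cation scavenger frees the acid without base, so neither the Z-enoate nor the acetate is touched.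

Step 18
Reactants: 20; 25
Product: 26 (5R,6R,7R,8R,10R)-8β-[(2Z)-4-acetoxy-2-methylbut-2-enoyloxy]-15-(triisopropylsilyloxy)-10α-methyl-5αH-eudesma-1,3,11(13)-trien-12,6α-olide
Conditions: PPh3, DIAD, toluene, 0 → 23 °C
Reagents that add atoms: none
Why: Mitsunobu esterification activates the alcohol and not the acid, so the Z-enoate cannot isomerize through an acylammonium; SN2 displacement of the equatorial 8α-oxyphosphonium by the carboxylate inverts C8 to the axial 8β-ester of the target.

Step 19
Reactants: 26
Product: 28 15-O-triisopropylsilyl ether of the target, (1R,6R,7R,8R,10R), via triene 27 (not isolated)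
Conditions: hν (300 nm), degassed Et2O, −45 °C; dark, −30 °C, 15 min; dimethyldioxirane (acetone, 1 equiv on triene), −45 °C
Reagents that add atoms: dimethyldioxirane, CC1(C)OO1
Why: Excitation of the homoannular diene, the only chromophore absorbing near 300 nm, cleaves the C5–C10 σ bond by conrotatory 6π electrocycloreversion, the reaction type that turns provitamin D into previtamin D and fused hexalins into cyclodeca-1,3,5-trienes. No ring is closed in the photochemical event (the ten-membered ring appears because the bond shared by rings A and B is cut); the oxirane is then closed by concerted spiro oxygen transfer from the dioxirane. The sense of conrotation follows the ground-state helicity of the diene (least motion: pseudoaxial groups turn inward). The trans-lactone holds ring B in the chair in which C6 is pseudoaxial and C9 pseudoequatorial on ring A, so C6 turns inward (C4=C5 ring-cis) and C9 outward (C1=C10 E), while C2=C3 stays cis because it was in the six-membered ring. The selectivity needed is therefore torquoselectivity, secured by the 5α-H/10α-CH3 cis fusion together with the 6α,7β-lactone; the 5β,10β-cis or a trans-fused isomer would give the wrong pair of geometries. The triene is not isolated because it recloses thermally (disrotatory, to a trans-fused hexalin) and photochemically; low temperature and irradiation at the long-wavelength edge of the diene band limit this. The dioxirane attacks C1=C10, the only electron-rich, strained trisubstituted alkene (C4=C5 carries two allylic C–O bonds, C2=C3 is disubstituted, the other two alkenes bear acceptors), and the E geometry becomes the trans epoxide. C1 and C10 are set by peripheral attack on the conformer with C14 on the β face, the arrangement 1(10)E-germacran-12,6α-olides generally adopt. The conformer first released by conrotation has C14 on the α face, hence the hold at −30 °C to let the C9–C10=C1–C2 unit turn through the ring before the oxidant is added.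

Step 20
Reactants: 28
Product: 29 (1R,6R,7R,8R,10R)-8-[(2Z)-4-acetoxy-2-methylbut-2-enoyloxy]-1,10-epoxy-15-hydroxygermacra-2Z,4E,11(13)-trien-12,6-olide (target)
Conditions: n-Bu4NF, AcOH (1:1), THF, 0 °C
Reagents that add atoms: none
Why: Buffered fluoride cleaves the primary silyl ether; no acid reaches the dienyl epoxide and no free alkoxide reaches the acetate or the methylene lactone.

## Compound list

1 | 4-methylphenol | Cc1ccc(O)cc1 | starting material
2 | allyltrimethylsilane | C=CC[Si](C)(C)C | starting material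
3 | 4-methyl-4-(prop-2-en-1-yl)cyclohexa-2,5-dien-1-one | C=CCC1(C)C=CC(=O)C=C1 | intermediate
4 | 2-(1-methyl-4-oxocyclohexa-2,5-dien-1-yl)acetaldehyde | O=CCC1(C)C=CC(=O)C=C1 | intermediate
5 | 4-tert-butoxy-4-oxobutanoic acid | CC(C)(C)OC(=O)CCC(=O)O | starting material
6 | (4R)-4-benzyl-1,3-oxazolidin-2-one | O=C1N[C@H](Cc2ccccc2)CO1 | starting material
7 | tert-butyl 4-[(4R)-4-benzyl-2-oxo-1,3-oxazolidin-3-yl]-4-oxobutanoate | CC(C)(C)OC(=O)CCC(=O)N1[C@H](Cc2ccccc2)COC1=O | intermediate
8 | tert-butyl (3R,4S)-3-{[(4R)-4-benzyl-2-oxo-1,3-oxazolidin-3-yl]carbonyl}-4-hydroxy-5-(1-methyl-4-oxocyclohexa-2,5-dien-1-yl)pentanoate | CC(C)(C)OC(=O)C[C@H]([C@@H](O)CC1(C)C=CC(=O)C=C1)C(=O)N1[C@H](Cc2ccccc2)COC1=O | intermediate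
9 | 4-O-triethylsilyl ether of 8 | CC(C)(C)OC(=O)C[C@H]([C@@H](O[Si](CC)(CC)CC)CC1(C)C=CC(=O)C=C1)C(=O)N1[C@H](Cc2ccccc2)COC1=O | intermediate
10 | tert-butyl (3S,4S)-3-(hydroxymethyl)-5-(4-hydroxy-1-methylcyclohexa-2,5-dien-1-yl)-4-(triethylsilyloxy)pentanoate (ring carbinol epimers) | CC(C)(C)OC(=O)C[C@H]([C@@H](O[Si](CC)(CC)CC)CC1(C)C=CC(O)C=C1)CO | intermediate
11 | tert-butyl (3R,4S)-3-formyl-5-(1-methyl-4-oxocyclohexa-2,5-dien-1-yl)-4-(triethylsilyloxy)pentanoate | CC(C)(C)OC(=O)C[C@H]([C@@H](O[Si](CC)(CC)CC)CC1(C)C=CC(=O)C=C1)C=O | intermediate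
12 | tert-butyl 2-[6α-hydroxy-10α-methyl-3-oxo-8α-(triethylsilyloxy)-5αH,7αH-bicyclo[4.4.0]dec-1-en-7-yl]acetate (germacrane locants, cis-fused) | CC(C)(C)OC(=O)C[C@H]1[C@H](O)[C@H]2CC(=O)C=C[C@@]2(C)C[C@@H]1O[Si](CC)(CC)CC | intermediate
13 | 10α-methyl-3-oxo-8α-(triethylsilyloxy)-5αH,7αH-13,15-dinoreudesm-1-en-12,6α-olide | O=C1C[C@H]2[C@H](O1)[C@H]3CC(=O)C=C[C@@]3(C)C[C@@H]2O[Si](CC)(CC)CC | intermediate
14 | 4-[(triisopropylsilyloxy)methyl] derivative of 13 (C4 epimers) | O=C1C[C@H]2[C@H](O1)[C@H]3C(CO[Si](C(C)C)(C(C)C)C(C)C)C(=O)C=C[C@@]3(C)C[C@@H]2O[Si](CC)(CC)CC | intermediate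
15 | 3-(trifluoromethylsulfonyloxy)-15-(triisopropylsilyloxy)-8α-(triethylsilyloxy)-10α-methyl-5αH,7αH-13-noreudesma-1,3-dien-12,6α-olide | O=C1C[C@H]2[C@H](O1)[C@H]3C(CO[Si](C(C)C)(C(C)C)C(C)C)=C(OS(=O)(=O)C(F)(F)F)C=C[C@@]3(C)C[C@@H]2O[Si](CC)(CC)CC | intermediate
16 | 15-(triisopropylsilyloxy)-8α-(triethylsilyloxy)-10α-methyl-5αH,7αH-13-noreudesma-1,3-dien-12,6α-olide | O=C1C[C@H]2[C@H](O1)[C@H]3C(CO[Si](C(C)C)(C(C)C)C(C)C)=CC=C[C@@]3(C)C[C@@H]2O[Si](CC)(CC)CC | intermediate
17 | 11-[(dimethylamino)methyl] derivative of 16 (C11 epimers) | CN(C)CC1C(=O)O[C@H]2[C@H]1[C@@H](O[Si](CC)(CC)CC)C[C@]3(C)C=CC=C(CO[Si](C(C)C)(C(C)C)C(C)C)[C@H]23 | intermediate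
18 | N-methyl ammonium iodide of 17 | C[N+](C)(C)CC1C(=O)O[C@H]2[C@H]1[C@@H](O[Si](CC)(CC)CC)C[C@]3(C)C=CC=C(CO[Si](C(C)C)(C(C)C)C(C)C)[C@H]23.[I-] | intermediate
19 | 15-(triisopropylsilyloxy)-8α-(triethylsilyloxy)-10α-methyl-5αH,7αH-eudesma-1,3,11(13)-trien-12,6α-olide | C=C1C(=O)O[C@H]2[C@H]1[C@@H](O[Si](CC)(CC)CC)C[C@]3(C)C=CC=C(CO[Si](C(C)C)(C(C)C)C(C)C)[C@H]23 | intermediate
20 | 8α-hydroxy-15-(triisopropylsilyloxy)-10α-methyl-5αH,7αH-eudesma-1,3,11(13)-trien-12,6α-olide | C=C1C(=O)O[C@H]2[C@H]1[C@@H](O)C[C@]3(C)C=CC=C(CO[Si](C(C)C)(C(C)C)C(C)C)[C@H]23 | intermediate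
21 | 3-methylfuran-2(5H)-one | CC1=CCOC1=O | starting material
22 | sodium (2Z)-4-hydroxy-2-methylbut-2-enoate | [Na+].[O-]C(=O)/C(C)=C\CO | intermediate
23 | 4-methoxybenzyl (2Z)-4-hydroxy-2-methylbut-2-enoate | COc1ccc(COC(=O)/C(C)=C\CO)cc1 | intermediate
24 | 4-methoxybenzyl (2Z)-4-acetoxy-2-methylbut-2-enoate | COc1ccc(COC(=O)/C(C)=C\COC(C)=O)cc1 | intermediate
25 | (2Z)-4-acetoxy-2-methylbut-2-enoic acid | OC(=O)/C(C)=C\COC(C)=O | intermediate
26 | (5R,6R,7R,8R,10R)-8β-[(2Z)-4-acetoxy-2-methylbut-2-enoyloxy]-15-(triisopropylsilyloxy)-10α-methyl-5αH-eudesma-1,3,11(13)-trien-12,6α-olide | C=C1C(=O)O[C@H]2[C@H]1[C@H](OC(=O)/C(C)=C\COC(C)=O)C[C@]3(C)C=CC=C(CO[Si](C(C)C)(C(C)C)C(C)C)[C@H]23 | intermediate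
27 | (6R,7R,8R)-8-[(2Z)-4-acetoxy-2-methylbut-2-enoyloxy]-15-(triisopropylsilyloxy)germacra-1(10)E,2Z,4(C3/C6 cis),11(13)-tetraen-12,6-olide | C=C1C(=O)O[C@@H]2/C=C(CO[Si](C(C)C)(C(C)C)C(C)C)\C=C/C=C(\C)C[C@@H](OC(=O)/C(C)=C\COC(C)=O)[C@@H]12 | intermediate
28 | 15-O-triisopropylsilyl ether of the target, (1R,6R,7R,8R,10R) | C=C1C(=O)O[C@@H]2/C=C(CO[Si](C(C)C)(C(C)C)C(C)C)\C=C/[C@H]3O[C@]3(C)C[C@@H](OC(=O)/C(C)=C\COC(C)=O)[C@@H]12 | intermediate
29 | (1R,6R,7R,8R,10R)-8-[(2Z)-4-acetoxy-2-methylbut-2-enoyloxy]-1,10-epoxy-15-hydroxygermacra-2Z,4E,11(13)-trien-12,6-olide | C=C1C(=O)O[C@@H]2/C=C(CO)\C=C/[C@H]3O[C@]3(C)C[C@@H](OC(=O)/C(C)=C\COC(C)=O)[C@@H]12 | target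

## Step count and least certain steps

Total: 20 steps. Longest linear sequence: 16 steps (1, 2, 4–14, 18–20, from 4-methylphenol).

**Step 19 (key step).** Three processes can fail:
- The photostationary state may hold little triene, with thermal or photochemical return to hexalins.
- Conrotation may run in the other sense if ring B leaves its chair, giving the 1(10)Z,4Z triene.
- Oxygen may be transferred to the wrong face if the first-formed C14-α conformer reacts before it relaxes, or if the C14-β conformer is not the preferred one.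

Fallback: change from substrate control to catalyst control of the face. The cold solution of 27 is added to the chiral dioxirane generated from the D-fructose-derived ketone and KHSO5 at −10 °C (Shi epoxidation). Its intrinsic preference on E-trisubstituted alkenes corresponds to the (1R,10R) epoxide, and since the alkene can present either face by rotation through the ring, the catalyst selects the conformer. The fallback sets out from 27 and returns at 28 and makes no new compound (F0).

**Step 8.** Reduction of the dienone before the aldehyde may lead to pinacol-type dimers or to over-reduction of the remaining enone. Attack on the other enone arm would give the C5/C10 diastereomer. Lactonization on the tert-butyl ester may be slow.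

**Step 18.** Backside attack at C8 passes the axial C1 of ring A and may be slow, so that acyl transfer with retention or no reaction takes over.

Fallback: oxidation/reduction, done before the methylene lactone exists. From 16:
- PPTS/MeOH gives the 8α-alcohol F3.
- Dess–Martin oxidation gives the 8-ketone F4.
- LiBH(s-Bu)3 at −78 °C (equatorial attack) gives the axial 8β-alcohol F5.
- Et3SiOTf/2,6-lutidine gives the 8β-silyl ether F6.
- Methylenation as in steps 12 and 13 proceeds through the Mannich base F7 and its methiodide F8 to the methylene lactone F9.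
- PPTS/MeOH gives the 8β-alcohol F10.
- Acylation with 25 through its 2,4,6-trichlorobenzoyl mixed anhydride (Et3N, toluene, no nucleophilic catalyst) returns to 26.

**Step 9.** The alkoxymethyl chloride may alkylate the enolate on oxygen, or the lactone may be enolized and alkylated.

Fallback: Mukaiyama-type hydroxymethylation. From 13, Me3SiOTf/Et3N gives the silyl dienol ether F1 (ketone only). Aqueous formaldehyde with Sc(OTf)3 gives the hydroxymethyl ketone F2. (i-Pr)3SiOTf/2,6-lutidine returns to 14.

## Further compounds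

F0 | step 19 | none | none
F1 | step 9 | 3-(trimethylsilyloxy)-8α-(triethylsilyloxy)-10α-methyl-5αH,7αH-13,15-dinoreudesma-1,3-dien-12,6α-olide | O=C1C[C@H]2[C@H](O1)[C@H]3C=C(O[Si](C)(C)C)C=C[C@@]3(C)C[C@@H]2O[Si](CC)(CC)CC
F2 | step 9 | 4-(hydroxymethyl) derivative of 13 (C4 epimers) | O=C1C[C@H]2[C@H](O1)[C@H]3C(CO)C(=O)C=C[C@@]3(C)C[C@@H]2O[Si](CC)(CC)CC
F3 | step 18 | 8α-hydroxy-15-(triisopropylsilyloxy)-10α-methyl-5αH,7αH-13-noreudesma-1,3-dien-12,6α-olide | O=C1C[C@H]2[C@H](O1)[C@H]3C(CO[Si](C(C)C)(C(C)C)C(C)C)=CC=C[C@@]3(C)C[C@@H]2O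
F4 | step 18 | 8-oxo-15-(triisopropylsilyloxy)-10α-methyl-5αH,7αH-13-noreudesma-1,3-dien-12,6α-olide | O=C1C[C@H]2[C@H](O1)[C@H]3C(CO[Si](C(C)C)(C(C)C)C(C)C)=CC=C[C@@]3(C)CC2=O
F5 | step 18 | 8β-hydroxy-15-(triisopropylsilyloxy)-10α-methyl-5αH,7αH-13-noreudesma-1,3-dien-12,6α-olide | O=C1C[C@H]2[C@H](O1)[C@H]3C(CO[Si](C(C)C)(C(C)C)C(C)C)=CC=C[C@@]3(C)C[C@H]2O
F6 | step 18 | 8β-(triethylsilyloxy) ether of F5 | O=C1C[C@H]2[C@H](O1)[C@H]3C(CO[Si](C(C)C)(C(C)C)C(C)C)=CC=C[C@@]3(C)C[C@H]2O[Si](CC)(CC)CC
F7 | step 18 | 11-[(dimethylamino)methyl] derivative of F6 (C11 epimers) | CN(C)CC1C(=O)O[C@H]2[C@H]1[C@H](O[Si](CC)(CC)CC)C[C@]3(C)C=CC=C(CO[Si](C(C)C)(C(C)C)C(C)C)[C@H]23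
F8 | step 18 | N-methyl ammonium iodide of F7 | C[N+](C)(C)CC1C(=O)O[C@H]2[C@H]1[C@H](O[Si](CC)(CC)CC)C[C@]3(C)C=CC=C(CO[Si](C(C)C)(C(C)C)C(C)C)[C@H]23.[I-]
F9 | step 18 | 15-(triisopropylsilyloxy)-8β-(triethylsilyloxy)-10α-methyl-5αH,7αH-eudesma-1,3,11(13)-trien-12,6α-olide | C=C1C(=O)O[C@H]2[C@H]1[C@H](O[Si](CC)(CC)CC)C[C@]3(C)C=CC=C(CO[Si](C(C)C)(C(C)C)C(C)C)[C@H]23
F10 | step 18 | 8β-hydroxy-15-(triisopropylsilyloxy)-10α-methyl-5αH,7αH-eudesma-1,3,11(13)-trien-12,6α-olide | C=C1C(=O)O[C@H]2[C@H]1[C@H](O)C[C@]3(C)C=CC=C(CO[Si](C(C)C)(C(C)C)C(C)C)[C@H]23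
A1 | alternative 1 | methyl (2Z)-2-(bromomethyl)-alk-2-enoate seco-aldehyde: 6,7-seco (2Z,4E)-dienal with 1,10-epoxide, 8-OSi(t-Bu)Me2 and 15-OSi(i-Pr)3 | O=C/C=C(CO[Si](C(C)C)(C(C)C)C(C)C)\C=C/[C@H]1O[C@]1(C)C[C@@H](O[Si](C)(C)C(C)(C)C)/C=C(\CBr)C(=O)OC
A2 | alternative 1 | (1R,6R,7S,8R,10R)-8-(tert-butyldimethylsilyloxy)-1,10-epoxy-15-(triisopropylsilyloxy)germacra-2Z,4E,11(13)-trien-12,6-olide | C=C1C(=O)O[C@@H]2/C=C(CO[Si](C(C)C)(C(C)C)C(C)C)\C=C/[C@H]3O[C@]3(C)C[C@@H](O[Si](C)(C)C(C)(C)C)[C@@H]12
A3 | alternative 2 | 13-membered bis-allylic ether (O between C6 and C13) with 1,10-epoxide, 2Z,4-diene, C7=C11, 8-, 12- and 15-silyloxy groups | C1/C=C(CO[Si](C(C)C)(C(C)C)C(C)C)\C=C/[C@H]2O[C@]2(C)C[C@@H](O[Si](C)(C)C(C)(C)C)/C=C(CO[Si](C)(C)C(C)(C)C)/CO1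
A4 | alternative 2 | ring-contracted ten-membered 6α-alcohol with 7-[3-(tert-butyldimethylsilyloxy)prop-1-en-2-yl] group | C=C(CO[Si](C)(C)C(C)(C)C)[C@H]1[C@H](O)/C=C(CO[Si](C(C)C)(C(C)C)C(C)C)\C=C/[C@H]2O[C@]2(C)C[C@H]1O[Si](C)(C)C(C)(C)C
A5 | alternative 3 | 2,3-seco triene: trans-lactone carrying a vinyl epoxide arm on C8–C9 and a (E)-dienyl arm on C6 | C=C[C@H]1O[C@]1(C)C[C@@H](O[Si](C)(C)C(C)(C)C)[C@H]2C(=C)C(=O)O[C@@H]2/C=C(CO[Si](C(C)C)(C(C)C)C(C)C)\C=C
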